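**Retrosynthetic overview**

- Feature: the contiguous triad C8 (tertiary carbinol carrying C17), C9 (side chain) and C10 (quaternary, C20 methyl) on one edge of ring B maps onto a para-quinol-derived (4R)-4-hydroxy-2-methylcyclohex-2-enone with C5 as the carbonyl.
- Key disconnections: C9–C11 and C1–C10, made in one three-component step (alkoxide-directed Grignard 1,4-addition, then Michael trapping of the C5–C10 enolate by a 2-silylated pent-1-en-3-one).
- Ring order: ring B comes from the arene of 4-(hydroxymethyl)phenol (dearomatisation, enzymatic desymmetrisation, C10 methylation); ring A is closed second by aldol condensation (C4–C5), followed by reductive methylation at C4 and reduction at C3.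
- Side chain and end game: C13 acetal → lactol → alkyne → ynoate → Me2CuLi for the (13Z)-enoate; saponification, desilylation and selective oxidation of C17 come last.

Key step: step 7

Remark: carbons are numbered as in labdane throughout, and the ene-reductase of step 3 is assumed to be chosen from an enantiocomplementary pair so that the (4R)-enone is formed.

**Route**

Step 1
Reactants: 1 4-(hydroxymethyl)phenol
Product: 2 4-{[(triisopropylsilyl)oxy]methyl}phenol
Conditions: TIPSCl (1.05 equiv), imidazole, DMF, 0 °C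
Reagents that add atoms: chlorotriisopropylsilane, CC(C)[Si](Cl)(C(C)C)C(C)C
Why: Imidazole-mediated silylation should take place at the neutral primary benzylic hydroxyl faster than at the phenol, which stays free for the dearomatisation.

Step 2
Reactants: 2 4-{[(triisopropylsilyl)oxy]methyl}phenol
Product: 3 4-hydroxy-4-{[(triisopropylsilyl)oxy]methyl}cyclohexa-2,5-dien-1-one
Conditions: PhI(OAc)2 (1.1 equiv), MeCN/H2O (4:1), 0 °C
Reagents that add atoms: water, O
Why: Oxidative dearomatisation of a para-substituted phenol by a trivalent iodine reagent, in which water captures the para carbon of the activated phenol to give the achiral para-quinol.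

Step 3
Reactants: 3 4-hydroxy-4-{[(triisopropylsilyl)oxy]methyl}cyclohexa-2,5-dien-1-one
Product: 4 (4R)-4-hydroxy-4-{[(triisopropylsilyl)oxy]methyl}cyclohex-2-en-1-one
Conditions: ene-reductase of the old yellow enzyme family (YqjM or OPR3, whichever delivers the (4R)-enone), NADP+ (cat.), glucose, glucose dehydrogenase, phosphate buffer pH 7.0 with 5% DMSO, 30 °C
Reagents that add atoms: none
Why: Enzymatic desymmetrisation of a prochiral 4,4-disubstituted cyclohexa-2,5-dienone by flavin-dependent trans-hydrogenation of one enantiotopic alkene sets C8, and the enone formed is a poor substrate for a second reduction.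

Step 4
Reactants: 4 (4R)-4-hydroxy-4-{[(triisopropylsilyl)oxy]methyl}cyclohex-2-en-1-one
Product: 5 (4R)-4-hydroxy-2-iodo-4-{[(triisopropylsilyl)oxy]methyl}cyclohex-2-en-1-one
Conditions: I2 (1.5 equiv), pyridine/CH2Cl2 (1:1), 0 °C → rt
Reagents that add atoms: iodine, II
Why: α-Iodination of an enone by conjugate addition of pyridine, iodination of the enolate and elimination places iodine only at C10 and leaves the tertiary alcohol untouched.

Step 5
Reactants: 5 (4R)-4-hydroxy-2-iodo-4-{[(triisopropylsilyl)oxy]methyl}cyclohex-2-en-1-one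
Product: 6 (4R)-4-hydroxy-2-methyl-4-{[(triisopropylsilyl)oxy]methyl}cyclohex-2-en-1-one
Conditions: Me4Sn (2 equiv), Pd(PPh3)4 (5 mol%), CuI (10 mol%), DMF, 60 °C, sealed tube
Reagents that add atoms: tetramethylstannane, C[Sn](C)(C)C
Why: Stille coupling of the 2-iodoenone (oxidative addition to zerovalent palladium, copper-assisted transmetalation, reductive elimination) installs the C20 methyl and tolerates the free hydroxyl and the silyl ether.

Step 6
Reactants: 7 (1-bromovinyl)trimethylsilane, 8 N-methoxy-N-methylpropanamide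
Product: 10 2-(trimethylsilyl)pent-1-en-3-one, via vinylmagnesium bromide 9 (not isolated)
Conditions: Mg, THF, reflux; then 8, 0 °C; aq. NH4Cl
Reagents that add atoms: none
Why: Weinreb ketone synthesis, in which the chelated tetrahedral magnesium intermediate releases the enone only on work-up, so that no second addition occurs.

Step 7
Reactants: 6 (4R)-4-hydroxy-2-methyl-4-{[(triisopropylsilyl)oxy]methyl}cyclohex-2-en-1-one, 11 2-(2-bromoethyl)-1,3-dioxolane, 10 2-(trimethylsilyl)pent-1-en-3-one
Product: 15 (2S,3S,4R)-3-[2-(1,3-dioxolan-2-yl)ethyl]-4-hydroxy-2-methyl-2-(3-oxopentyl)-4-{[(triisopropylsilyl)oxy]methyl}cyclohexan-1-one, via Grignard reagent 12 (not isolated), via magnesium enolate 13 (not isolated), via α-silyl diketone 14 (not isolated)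
Conditions: 11, Mg, THF, 25 °C; 6 added to 12 (2.3 equiv), THF, −78 → −20 °C; then 10 (1.5 equiv), −78 → 0 °C; then K2CO3, MeOH, 0 °C; aq. NH4Cl
Reagents that add atoms: none
Why: One equivalent of 12 turns the C8 hydroxyl into a bromomagnesium alkoxide, and a second equivalent bound to that alkoxide transfers the C11 carbon to C9 on the oxygen-bearing face, giving the regiodefined C5–C10 magnesium enolate 13; 13 then adds through C10 to the β-carbon of 10, and methanolic K2CO3 removes the carbon-bound silyl group of adduct 14. The closest known reaction types are the alkoxide-directed 1,4-addition of Grignard reagents to 4-oxido enones and the Michael trapping of conjugate-addition enolates by α-silyl vinyl ketones (the first stage of a Robinson annulation), in which the silyl group stabilises the adduct anion and suppresses oligomerisation of the acceptor. No ring is closed in this step; only the C9–C11 and C1–C10 bonds are formed. C9 is set by the C8 alkoxide through syn delivery, and the quaternary C10 is set by the new C9 chain, which lies pseudoaxial to avoid allylic strain with the C10 methyl so that 10 enters on the opposite face and C20 ends cis to C11. The step needs 1,4- over 1,2-addition and C-alkylation at C10 instead of C6 or oxygen: intramolecular delivery from the alkoxide secures the first and the fixed position of the enolate double bond the second.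

Step 8
Reactants: 15 (2S,3S,4R)-3-[2-(1,3-dioxolan-2-yl)ethyl]-4-hydroxy-2-methyl-2-(3-oxopentyl)-4-{[(triisopropylsilyl)oxy]methyl}cyclohexan-1-one
Product: 17 (8R,9S,10S)-bicyclic enone (ring A 4-methyl-4-en-3-one; C10 methyl; C9 2-(1,3-dioxolan-2-yl)ethyl; C8 hydroxyl and CH2OTIPS), via aldol ketol 16 (not isolated)
Conditions: NaOMe, MeOH, 60 °C
Reagents that add atoms: none
Why: Intramolecular aldol condensation (second stage of a Robinson annulation), in which the C4 enolate of the ethyl ketone closes ring A on the C5 carbonyl in a 6-(enolendo)-exo-trig mode and the ketol dehydrates to the conjugated enone; no existing stereocentre can epimerise.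

Step 9
Reactants: 17 (8R,9S,10S)-bicyclic enone
Product: 19 (5S,8R,9S,10R)-trans-decalin 4,4-dimethyl-3-ketone (C9 2-(1,3-dioxolan-2-yl)ethyl; C8 hydroxyl and CH2OTIPS), via lithium enolate 18 (not isolated)
Conditions: Li (2.2 equiv), NH3/THF, −78 °C, no added proton source; then MeI (excess), −78 → −33 °C; NH4Cl
Reagents that add atoms: iodomethane, CI
Why: Dissolving-metal reduction of the enone with regiospecific C-methylation of the C3–C4 enolate (reductive alkylation); the C8 hydroxyl supplies the single proton needed, the C5 carbanion is protonated axially on the face opposite the C10 methyl to set the trans ring fusion, and methylation at C4 completes the gem-dimethyl group.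

Step 10
Reactants: 19 (5S,8R,9S,10R)-trans-decalin 4,4-dimethyl-3-ketone
Product: 20 (3R,5S,8R,9S,10R)-3,8-diol (C9 2-(1,3-dioxolan-2-yl)ethyl; C17 OTIPS)
Conditions: NaBH4, MeOH, 0 °C
Reagents that add atoms: none
Why: Hydride reduction of the 4,4-dimethyl-3-ketone, in which axial delivery on the face away from the axial C4 and C10 methyl groups gives the equatorial (3R) alcohol.

Step 11
Reactants: 20 (3R,5S,8R,9S,10R)-3,8-diol
Product: 21 (3R,5S,8R,9S,10R)-8,13-epoxy-13-ol lactol (both C13 epimers; C3 hydroxyl; C17 OTIPS)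
Conditions: pyridinium p-toluenesulfonate (0.3 equiv), acetone/H2O (4:1), 60 °C
Reagents that add atoms: water, O
Why: Acid-catalysed acetal hydrolysis, after which the C13 aldehyde is captured by the C8 hydroxyl as the six-membered lactol; the acid-stable primary TIPS ether keeps O17 out of an intramolecular bicyclic acetal.

Step 12
Reactants: 21 (3R,5S,8R,9S,10R)-8,13-epoxy-13-ol lactol
Product: 23 (3R,5S,8R,9S,10R)-alkyne diol (C9 but-3-ynyl; C3 and C8 hydroxyls; C17 OTIPS), via hydroxy aldehyde 22 (not isolated)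
Conditions: dimethyl (1-diazo-2-oxopropyl)phosphonate (2 equiv), K2CO3, MeOH, 0 → 40 °C
Reagents that add atoms: dimethyl (1-diazo-2-oxopropyl)phosphonate, CC(=O)C(=[N+]=[N-])P(=O)(OC)OC
Why: Seyferth–Gilbert homologation with the Ohira–Bestmann reagent acts on the open hydroxy aldehyde in equilibrium with the lactol, a standard passage from lactols to alkynols that adds C14.

Step 13
Reactants: 23 (3R,5S,8R,9S,10R)-alkyne diol
Product: 24 (3R,5S,8R,9S,10R)-3,8-bis(triethylsilyl) ether of the alkyne (C17 OTIPS)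
Conditions: TESOTf (3 equiv), 2,6-lutidine, CH2Cl2, 0 °C → rt
Reagents that add atoms: triethylsilyl trifluoromethanesulfonate, CC[Si](CC)(CC)OS(=O)(=O)C(F)(F)F
Why: A silyl triflate is reactive enough for the hindered secondary C3 and axial tertiary C8 hydroxyls, and capping both removes acidic protons and blocks oxa-Michael addition of O8 to C13 at the ynoate stage.

Step 14
Reactants: 24 (3R,5S,8R,9S,10R)-3,8-bis(triethylsilyl) ether of the alkyne
Product: 26 methyl alk-13-yn-15-oate (3,8-bis-TES; C17 OTIPS), via lithium acetylide 25 (not isolated)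
Conditions: n-BuLi (1.1 equiv), THF, −78 °C; ClCO2Me, −78 → 0 °C
Reagents that add atoms: methyl chloroformate, COC(=O)Cl
Why: Deprotonation of the terminal alkyne and C-acylation of the lithium acetylide with a chloroformate gives the ynoate and adds C15.

Step 15
Reactants: 26 methyl alk-13-yn-15-oate
Product: 28 methyl (13Z)-enoate (3,8-bis-TES; C17 OTIPS), via alkenylcopper adduct 27 (not isolated)
Conditions: Me2CuLi (2 equiv, from MeLi and CuI), THF, −78 °C; MeOH at −78 °C, then aq. NH4Cl
Reagents that add atoms: lithium dimethylcuprate, [Li+].C[Cu-]C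
Why: Syn carbocupration of the ynoate places the C16 methyl and copper cis, and protonation with retention at −78 °C, before the adduct can equilibrate through an allenoate, gives the (13Z)-enoate with the chain cis to the ester.

Step 16
Reactants: 28 methyl (13Z)-enoate
Product: 29 (13Z)-enoic acid (3,8-bis-TES; C17 OTIPS)
Conditions: LiOH·H2O, THF/MeOH/H2O, 50 °C; aq. HCl to pH 4
Reagents that add atoms: lithium hydroxide, [Li+].[OH-]
Why: Saponification is placed before the base-sensitive α-hydroxy aldehyde exists, and hydroxide should affect neither the hindered silyl ethers nor the alkene geometry.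

Step 17
Reactants: 29 (13Z)-enoic acid (3,8-bis-TES; C17 OTIPS)
Product: 30 (3R,5S,8R,9S,10R,13Z)-3,8,17-trihydroxylabd-13-en-15-oic acid
Conditions: HF·pyridine (excess), THF, 0 → 40 °C
Reagents that add atoms: none
Why: Fluoride-driven cleavage of the three Si–O bonds under weakly acidic conditions that should not isomerise the (Z)-enoic acid.

Step 18
Reactants: 30 (3R,5S,8R,9S,10R,13Z)-3,8,17-trihydroxylabd-13-en-15-oic acid
Product: 31 (3R,5S,8R,9S,10R,13Z)-3,8-dihydroxy-17-oxolabd-13-en-15-oic acid
Conditions: (2,2,6,6-tetramethylpiperidin-1-yl)oxyl (TEMPO, 0.1 equiv), PhI(OAc)2 (1.1 equiv), anhydrous CH2Cl2/MeCN, 0 °C → rt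
Reagents that add atoms: none
Why: Oxoammonium-mediated oxidation is selective for the primary C17 alcohol over the hindered secondary C3 and tertiary C8 hydroxyls and stops at the aldehyde without water, so the target forms with no further protecting-group step on the α-hydroxy aldehyde.

**Compound list**

1 | 4-(hydroxymethyl)phenol | OCc1ccc(O)cc1 | starting material
2 | 4-{[(triisopropylsilyl)oxy]methyl}phenol | Oc1ccc(CO[Si](C(C)C)(C(C)C)C(C)C)cc1 | intermediate
3 | 4-hydroxy-4-{[(triisopropylsilyl)oxy]methyl}cyclohexa-2,5-dien-1-one | O=C1C=CC(O)(CO[Si](C(C)C)(C(C)C)C(C)C)C=C1 | intermediate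
4 | (4R)-4-hydroxy-4-{[(triisopropylsilyl)oxy]methyl}cyclohex-2-en-1-one | O=C1C=C[C@@](O)(CO[Si](C(C)C)(C(C)C)C(C)C)CC1 | intermediate
5 | (4R)-4-hydroxy-2-iodo-4-{[(triisopropylsilyl)oxy]methyl}cyclohex-2-en-1-one | O=C1C(I)=C[C@@](O)(CO[Si](C(C)C)(C(C)C)C(C)C)CC1 | intermediate
6 | (4R)-4-hydroxy-2-methyl-4-{[(triisopropylsilyl)oxy]methyl}cyclohex-2-en-1-one | CC1=C[C@@](O)(CO[Si](C(C)C)(C(C)C)C(C)C)CCC1=O | intermediate
7 | (1-bromovinyl)trimethylsilane | C=C(Br)[Si](C)(C)C | starting material
8 | N-methoxy-N-methylpropanamide | CCC(=O)N(C)OC | starting material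
9 | 1-(trimethylsilyl)vinylmagnesium bromide (not isolated) | C=C([Mg]Br)[Si](C)(C)C | intermediate
10 | 2-(trimethylsilyl)pent-1-en-3-one | CCC(=O)C(=C)[Si](C)(C)C | intermediate
11 | 2-(2-bromoethyl)-1,3-dioxolane | BrCCC1OCCO1 | starting material
12 | 2-(1,3-dioxolan-2-yl)ethylmagnesium bromide (not isolated) | Br[Mg]CCC1OCCO1 | intermediate
13 | bis(bromomagnesium) salt of (3S,4R)-3-[2-(1,3-dioxolan-2-yl)ethyl]-2-methyl-4-{[(triisopropylsilyl)oxy]methyl}cyclohex-1-ene-1,4-diol, the C5–C10 enolate and C8 alkoxide (not isolated) | O3CCOC3CC[C@H]1C(C)=C(O[Mg]Br)CC[C@]1(O[Mg]Br)CO[Si](C(C)C)(C(C)C)C(C)C | intermediate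
14 | (2S,3S,4R)-3-[2-(1,3-dioxolan-2-yl)ethyl]-4-hydroxy-2-methyl-2-[3-oxo-2-(trimethylsilyl)pentyl]-4-{[(triisopropylsilyl)oxy]methyl}cyclohexan-1-one, both epimers at the silylated carbon (not isolated) | O3CCOC3CC[C@H]1[C@](C)(CC(C(=O)CC)[Si](C)(C)C)C(=O)CC[C@]1(O)CO[Si](C(C)C)(C(C)C)C(C)C | intermediate
15 | (2S,3S,4R)-3-[2-(1,3-dioxolan-2-yl)ethyl]-4-hydroxy-2-methyl-2-(3-oxopentyl)-4-{[(triisopropylsilyl)oxy]methyl}cyclohexan-1-one | O3CCOC3CC[C@H]1[C@](C)(CCC(=O)CC)C(=O)CC[C@]1(O)CO[Si](C(C)C)(C(C)C)C(C)C | intermediate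
16 | (8R,9S,10S)-aldol ketol: decalin with C3 ketone, C4 methyl, C5 hydroxyl (C4 and C5 epimers), C10 methyl, C9 2-(1,3-dioxolan-2-yl)ethyl, C8 hydroxyl and CH2OTIPS (not isolated) | O3CCOC3CC[C@H]1[C@]2(C)CCC(=O)C(C)C2(O)CC[C@]1(O)CO[Si](C(C)C)(C(C)C)C(C)C | intermediate
17 | (8R,9S,10S)-bicyclic enone: 4-methyl-4-en-3-one in ring A, C10 methyl, C9 2-(1,3-dioxolan-2-yl)ethyl, C8 hydroxyl and CH2OTIPS | O3CCOC3CC[C@H]1[C@]2(C)CCC(=O)C(C)=C2CC[C@]1(O)CO[Si](C(C)C)(C(C)C)C(C)C | intermediate
18 | (5S,8R,9S,10R)-dilithium salt: C3–C4 enolate and C8 alkoxide of the trans-decalin (not isolated) | O3CCOC3CC[C@H]1[C@]2(C)CCC(O[Li])=C(C)[C@H]2CC[C@]1(O[Li])CO[Si](C(C)C)(C(C)C)C(C)C | intermediate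
19 | (5S,8R,9S,10R)-trans-decalin 4,4-dimethyl-3-ketone with C10 methyl, C9 2-(1,3-dioxolan-2-yl)ethyl, C8 hydroxyl and CH2OTIPS | O3CCOC3CC[C@H]1[C@]2(C)CCC(=O)C(C)(C)[C@H]2CC[C@]1(O)CO[Si](C(C)C)(C(C)C)C(C)C | intermediate
20 | (3R,5S,8R,9S,10R)-3,8-diol with C9 2-(1,3-dioxolan-2-yl)ethyl and C17 OTIPS | O3CCOC3CC[C@H]1[C@]2(C)CC[C@@H](O)C(C)(C)[C@H]2CC[C@]1(O)CO[Si](C(C)C)(C(C)C)C(C)C | intermediate
21 | (3R,5S,8R,9S,10R)-8,13-epoxy-13-ol lactol (C13 epimers) with C3 hydroxyl and C17 OTIPS | OC4CC[C@H]1[C@]2(C)CC[C@@H](O)C(C)(C)[C@H]2CC[C@]1(O4)CO[Si](C(C)C)(C(C)C)C(C)C | intermediate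
22 | (3R,5S,8R,9S,10R)-3,8-dihydroxy C13 aldehyde, open form of 21 (not isolated) | O=CCC[C@H]1[C@]2(C)CC[C@@H](O)C(C)(C)[C@H]2CC[C@]1(O)CO[Si](C(C)C)(C(C)C)C(C)C | intermediate
23 | (3R,5S,8R,9S,10R)-alkyne diol: C9 but-3-ynyl, C3 and C8 hydroxyls, C17 OTIPS | C#CCC[C@H]1[C@]2(C)CC[C@@H](O)C(C)(C)[C@H]2CC[C@]1(O)CO[Si](C(C)C)(C(C)C)C(C)C | intermediate
24 | (3R,5S,8R,9S,10R)-alkyne with C3 and C8 OTES and C17 OTIPS | C#CCC[C@H]1[C@]2(C)CC[C@@H](O[Si](CC)(CC)CC)C(C)(C)[C@H]2CC[C@]1(O[Si](CC)(CC)CC)CO[Si](C(C)C)(C(C)C)C(C)C | intermediate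
25 | lithium acetylide of 24 (not isolated) | [Li]C#CCC[C@H]1[C@]2(C)CC[C@@H](O[Si](CC)(CC)CC)C(C)(C)[C@H]2CC[C@]1(O[Si](CC)(CC)CC)CO[Si](C(C)C)(C(C)C)C(C)C | intermediate
26 | (3R,5S,8R,9S,10R)-methyl alk-13-yn-15-oate with C3 and C8 OTES and C17 OTIPS | COC(=O)C#CCC[C@H]1[C@]2(C)CC[C@@H](O[Si](CC)(CC)CC)C(C)(C)[C@H]2CC[C@]1(O[Si](CC)(CC)CC)CO[Si](C(C)C)(C(C)C)C(C)C | intermediate
27 | alkenylcopper adduct of 26, copper at C14 cis to the C16 methyl (not isolated) | C/C(=C(\[Cu])C(=O)OC)CC[C@H]1[C@]2(C)CC[C@@H](O[Si](CC)(CC)CC)C(C)(C)[C@H]2CC[C@]1(O[Si](CC)(CC)CC)CO[Si](C(C)C)(C(C)C)C(C)C | intermediate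
28 | (3R,5S,8R,9S,10R,13Z)-methyl enoate with C3 and C8 OTES and C17 OTIPS | C/C(=C/C(=O)OC)CC[C@H]1[C@]2(C)CC[C@@H](O[Si](CC)(CC)CC)C(C)(C)[C@H]2CC[C@]1(O[Si](CC)(CC)CC)CO[Si](C(C)C)(C(C)C)C(C)C | intermediate
29 | (3R,5S,8R,9S,10R,13Z)-enoic acid with C3 and C8 OTES and C17 OTIPS | C/C(=C/C(=O)O)CC[C@H]1[C@]2(C)CC[C@@H](O[Si](CC)(CC)CC)C(C)(C)[C@H]2CC[C@]1(O[Si](CC)(CC)CC)CO[Si](C(C)C)(C(C)C)C(C)C | intermediate
30 | (3R,5S,8R,9S,10R,13Z)-3,8,17-trihydroxylabd-13-en-15-oic acid | C/C(=C/C(=O)O)CC[C@H]1[C@]2(C)CC[C@@H](O)C(C)(C)[C@H]2CC[C@]1(O)CO | intermediate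
31 | (3R,5S,8R,9S,10R,13Z)-3,8-dihydroxy-17-oxolabd-13-en-15-oic acid | C/C(=C/C(=O)O)CC[C@H]1[C@]2(C)CC[C@@H](O)C(C)(C)[C@H]2CC[C@]1(O)C=O | target

**Step count and risks**

Total step count: 18. Longest linear sequence: 17 steps (steps 1–5 and 7–18); step 6 is a one-step side branch.

The three steps most likely to fail:

Step 7. Oligomerisation of the acceptor and proton transfer may outrun C-alkylation of the hindered tetrasubstituted magnesium enolate. The C8 magnesium alkoxide may also steer the acceptor to the wrong face of C10, and 1,2-addition of the Grignard reagent is a further loss channel. Fallback: setting out from 6, the directed conjugate addition of 12 is run alone and quenched with aq. NH4Cl to give the conjugate-addition ketone F1 as a mixture of C10 epimers. Its more substituted enolate is then formed under protic, equilibrating conditions (KOH cat., MeOH, 0 °C) and added to pent-1-en-3-one, the classical base-mediated Michael stage of a Robinson annulation, with no metal alkoxide to misdirect the acceptor. The route is rejoined at 15.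

Step 3. The enzyme may bind the bulky silyloxymethyl quinol poorly or distinguish the two enantiotopic alkenes weakly, giving slow conversion or low enantiomeric purity. Fallback: setting out from 3, both alkenes are hydrogenated (H2, Rh/Al2O3, EtOAc) to the achiral hydroxy ketone F2, and N-(trimethylsilyl)imidazole caps the tertiary hydroxyl to give the silyloxy ketone F3. Enantioselective deprotonation with a homochiral lithium amide (lithium bis(1-phenylethyl)amide of the appropriate configuration, TMSCl present, THF, −100 °C) gives the silyl enol ether F4. Saegusa–Ito oxidation (Pd(OAc)2, MeCN) gives the silyloxy enone F5, and citric acid in MeOH frees the hydroxyl, rejoining the route at 4.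

Step 18. Competing oxidation at C3, over-oxidation of the aldehyde or glycol-type cleavage at the C8–C17 diol may erode the chemoselectivity on this polar substrate. Fallback: setting out from 30, both the C17 and the C3 carbinols are oxidised with Dess–Martin periodinane (excess, CH2Cl2/MeCN) to the keto aldehyde F6. A ketone-selective Luche reduction in aqueous ethanol (NaBH4, CeCl3·7H2O, −15 °C) follows, in which the α-hydroxy aldehyde is held as its hydrate and the C3 ketone is reduced from the axial direction. The route is rejoined at 31.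

**Further compounds**

F1 | step 7 | (3S,4R)-3-[2-(1,3-dioxolan-2-yl)ethyl]-4-hydroxy-2-methyl-4-{[(triisopropylsilyl)oxy]methyl}cyclohexan-1-one (C2 epimers) | O3CCOC3CC[C@H]1C(C)C(=O)CC[C@]1(O)CO[Si](C(C)C)(C(C)C)C(C)C
F2 | step 3 | 4-hydroxy-4-{[(triisopropylsilyl)oxy]methyl}cyclohexan-1-one | O=C1CCC(O)(CO[Si](C(C)C)(C(C)C)C(C)C)CC1
F3 | step 3 | 4-{[(triisopropylsilyl)oxy]methyl}-4-[(trimethylsilyl)oxy]cyclohexan-1-one | O=C1CCC(O[Si](C)(C)C)(CO[Si](C(C)C)(C(C)C)C(C)C)CC1
F4 | step 3 | (4R)-4-{[(triisopropylsilyl)oxy]methyl}-1,4-bis[(trimethylsilyl)oxy]cyclohex-1-ene | C[Si](C)(C)OC1=CC[C@@](O[Si](C)(C)C)(CO[Si](C(C)C)(C(C)C)C(C)C)CC1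
F5 | step 3 | (4R)-4-{[(triisopropylsilyl)oxy]methyl}-4-[(trimethylsilyl)oxy]cyclohex-2-en-1-one | O=C1C=C[C@@](O[Si](C)(C)C)(CO[Si](C(C)C)(C(C)C)C(C)C)CC1
F6 | step 18 | (5S,8R,9S,10R,13Z)-8-hydroxy-3,17-dioxolabd-13-en-15-oic acid | C/C(=C/C(=O)O)CC[C@H]1[C@]2(C)CCC(=O)C(C)(C)[C@H]2CC[C@]1(O)C=O
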